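**Retrosynthetic overview**
- The only ring, the 33-membered lactone, is closed last by macrolactonization of 32-hydroxydotriacontanoic acid (C1 acyl–O bond).
- The seco acid comes from a C32 chain carrying a ketone at C18, removed by Wolff–Kishner reduction with concurrent ester saponification.
- The C18 ketone comes from dehydration and hydrogenation of a β-hydroxy ketone made by an intermolecular boron aldol reaction that forms C16–C17 and joins two C16 halves.
- Fragment A (C17–C32, methyl ketone) comes from 15-pentadecanolide via Weinreb amide and MeMgBr; fragment B (C1–C16, ester aldehyde) comes from 16-hexadecanolide via methanolysis and oxidation.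

Assumption: the target has no stereocentre (it is achiral), so it is made as the one compound drawn; the racemic carbinol centre created in step 6 is erased in step 7.

**Route**

Step 1
Reactants: 1 15-pentadecanolide (oxacyclohexadecan-2-one)
Product: 2 15-hydroxy-N-methoxy-N-methylpentadecanamide
Conditions: MeNH(OMe)·HCl (1.6 equiv), iPrMgCl (3.2 equiv), THF, −20 → 0 °C; then 1 M aq HCl
Reagents that add atoms: N,O-dimethylhydroxylamine hydrochloride, CNOC.Cl
Why: The chloromagnesium amide formed in the flask opens the unstrained lactone by aminolysis (Weinreb amide formation), and the 16-membered ring cannot re-close under these conditions.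

Step 2
Reactants: 2 15-hydroxy-N-methoxy-N-methylpentadecanamide
Product: 3 15-[(tert-butyldimethylsilyl)oxy]-N-methoxy-N-methylpentadecanamide
Conditions: TBSCl (1.2 equiv), imidazole (2.5 equiv), DMF, rt
Reagents that add atoms: tert-butyldimethylsilyl chloride, CC(C)(C)[Si](C)(C)Cl
Why: Standard silylation of a primary alcohol gives a TBS ether that tolerates the Grignard, boron aldol, mesylation and hydrogenation steps ahead.

Step 3
Reactants: 3 15-[(tert-butyldimethylsilyl)oxy]-N-methoxy-N-methylpentadecanamide
Product: 5 16-[(tert-butyldimethylsilyl)oxy]hexadecan-2-one, via tetrahedral magnesium adduct 4 (not isolated)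
Conditions: MeMgBr (1.5 equiv), THF, 0 °C; then sat. aq NH4Cl
Reagents that add atoms: methylmagnesium bromide, C[Mg]Br
Why: Weinreb ketone synthesis, in which the chelated tetrahedral adduct resists a second addition and releases the methyl ketone only on work-up.

Step 4
Reactants: 6 16-hexadecanolide (oxacycloheptadecan-2-one)
Product: 7 methyl 16-hydroxyhexadecanoate
Conditions: MeOH (solvent), H2SO4 (cat.), reflux; then NaHCO3
Reagents that add atoms: methanol, CO
Why: Acid-catalysed transesterification (methanolysis) of the macrolactone is driven to the open hydroxy ester by the large excess of methanol.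

Step 5
Reactants: 7 methyl 16-hydroxyhexadecanoate
Product: 8 methyl 16-oxohexadecanoate
Conditions: TEMPO (10 mol%), PhI(OAc)2 (1.1 equiv), CH2Cl2, rt; used promptly
Reagents that add atoms: none
Why: The TEMPO/PhI(OAc)2 oxidation stops cleanly at the aldehyde for primary alcohols and leaves the methyl ester untouched.

Step 6
Reactants: 5 16-[(tert-butyldimethylsilyl)oxy]hexadecan-2-one, 8 methyl 16-oxohexadecanoate
Product: 11 methyl rac-32-[(tert-butyldimethylsilyl)oxy]-16-hydroxy-18-oxodotriacontanoate, via dicyclohexylboron enolate 9 (not isolated), via boron aldolate 10 (not isolated)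
Conditions: Cy2BCl (1.3 equiv), Et3N (1.5 equiv), Et2O, 0 °C, 1 h; then 8 in Et2O/CH2Cl2, −40 → 0 °C; then pH 7 buffer (NaH2PO4/Na2HPO4), MeOH, 30% H2O2, 0 °C
Reagents that add atoms: none
Why: In this intermolecular boron-mediated aldol reaction Cy2BCl/Et3N enolises the methyl ketone on its CH3 side and the non-basic boron enolate adds to the aldehyde in preference to the ester, forming C16–C17; the C16 carbinol is formed racemic, which is immaterial because it is eliminated in step 7.

Step 7
Reactants: 11 methyl rac-32-[(tert-butyldimethylsilyl)oxy]-16-hydroxy-18-oxodotriacontanoate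
Product: 13 methyl (16E)-32-[(tert-butyldimethylsilyl)oxy]-18-oxodotriacont-16-enoate, via β-mesyloxy ketone 12 (not isolated)
Conditions: MsCl (1.5 equiv), Et3N (4 equiv), CH2Cl2, 0 °C → rt
Reagents that add atoms: none
Why: Mesylation followed by E1cB elimination through the ketone enolate gives the conjugated E-enone, completing the aldol condensation.

Step 8
Reactants: 13 methyl (16E)-32-[(tert-butyldimethylsilyl)oxy]-18-oxodotriacont-16-enoate
Product: 14 methyl 32-[(tert-butyldimethylsilyl)oxy]-18-oxodotriacontanoate
Conditions: H2 (1 atm), 10% Pd/C (palladium on carbon), EtOAc, 30 °C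
Reagents that add atoms: none
Why: Catalytic hydrogenation saturates the conjugated C=C bond while the aliphatic ketone, ester and silyl ether are inert in EtOAc.

Step 9
Reactants: 14 methyl 32-[(tert-butyldimethylsilyl)oxy]-18-oxodotriacontanoate
Product: 15 methyl 32-hydroxy-18-oxodotriacontanoate
Conditions: HF·pyridine, THF/pyridine, 0 °C → rt
Reagents that add atoms: none
Why: Fluoride-driven desilylation frees the primary alcohol without touching ketone or ester, so that no silyl group enters the hot alkaline step.

Step 10
Reactants: 15 methyl 32-hydroxy-18-oxodotriacontanoate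
Product: 17 32-hydroxydotriacontanoic acid, via hydrazone potassium salt 16 (not isolated)
Conditions: N2H4·H2O (10 equiv), KOH (10 equiv), diethylene glycol, 130 °C, 2 h; then 195–200 °C with removal of water, 4 h (N2 atmosphere); then aq HCl
Reagents that add atoms: potassium hydroxide, [K+].[OH-]
Why: Wolff–Kishner reduction (Huang-Minlon procedure) converts the C18 ketone to CH2 through its hydrazone while the same hot KOH saponifies the methyl ester, a classical sequence for long-chain ω-hydroxy acids.

Step 11
Reactants: 17 32-hydroxydotriacontanoic acid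
Product: 19 oxacyclotritriacontan-2-one (32-dotriacontanolide, the target), via mixed anhydride 18 (not isolated)
Conditions: 2,4,6-trichlorobenzoyl chloride (1.2 equiv), Et3N (1.5 equiv), THF, 40 °C, 2 h; then syringe-pump addition over 10 h to DMAP (6 equiv) in toluene, reflux, final concentration about 1 mM
Reagents that add atoms: none
Why: Yamaguchi macrolactonization activates the acid as a mixed anhydride, and under high dilution the strain-free 33-membered ring closes in preference to oligomerising.

**Compound list**

1 | 15-pentadecanolide (oxacyclohexadecan-2-one) | O=C1CCCCCCCCCCCCCCO1 | starting material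
2 | 15-hydroxy-N-methoxy-N-methylpentadecanamide | CON(C)C(=O)CCCCCCCCCCCCCCO | intermediate
3 | 15-[(tert-butyldimethylsilyl)oxy]-N-methoxy-N-methylpentadecanamide | CON(C)C(=O)CCCCCCCCCCCCCCO[Si](C)(C)C(C)(C)C | intermediate
4 | bromomagnesium 16-[(tert-butyldimethylsilyl)oxy]-2-[methoxy(methyl)amino]hexadecan-2-olate (tetrahedral adduct, formed in the flask, not isolated) | CON(C)C(C)(O[Mg]Br)CCCCCCCCCCCCCCO[Si](C)(C)C(C)(C)C | intermediate
5 | 16-[(tert-butyldimethylsilyl)oxy]hexadecan-2-one (fragment A) | CC(=O)CCCCCCCCCCCCCCO[Si](C)(C)C(C)(C)C | intermediate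
6 | 16-hexadecanolide (oxacycloheptadecan-2-one) | O=C1CCCCCCCCCCCCCCCO1 | starting material
7 | methyl 16-hydroxyhexadecanoate | COC(=O)CCCCCCCCCCCCCCCO | intermediate
8 | methyl 16-oxohexadecanoate (fragment B) | COC(=O)CCCCCCCCCCCCCCC=O | intermediate
9 | dicyclohexyl({16-[(tert-butyldimethylsilyl)oxy]hexadec-1-en-2-yl}oxy)borane (boron enolate, not isolated) | C=C(OB(C1CCCCC1)C1CCCCC1)CCCCCCCCCCCCCCO[Si](C)(C)C(C)(C)C | intermediate
10 | methyl rac-32-[(tert-butyldimethylsilyl)oxy]-16-[(dicyclohexylboranyl)oxy]-18-oxodotriacontanoate (boron aldolate, not isolated) | COC(=O)CCCCCCCCCCCCCCC(OB(C1CCCCC1)C1CCCCC1)CC(=O)CCCCCCCCCCCCCCO[Si](C)(C)C(C)(C)C | intermediate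
11 | methyl rac-32-[(tert-butyldimethylsilyl)oxy]-16-hydroxy-18-oxodotriacontanoate (racemic at C16) | COC(=O)CCCCCCCCCCCCCCC(O)CC(=O)CCCCCCCCCCCCCCO[Si](C)(C)C(C)(C)C | intermediate
12 | methyl rac-32-[(tert-butyldimethylsilyl)oxy]-16-[(methanesulfonyl)oxy]-18-oxodotriacontanoate (not isolated) | COC(=O)CCCCCCCCCCCCCCC(OS(C)(=O)=O)CC(=O)CCCCCCCCCCCCCCO[Si](C)(C)C(C)(C)C | intermediate
13 | methyl (16E)-32-[(tert-butyldimethylsilyl)oxy]-18-oxodotriacont-16-enoate | COC(=O)CCCCCCCCCCCCCC/C=C/C(=O)CCCCCCCCCCCCCCO[Si](C)(C)C(C)(C)C | intermediate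
14 | methyl 32-[(tert-butyldimethylsilyl)oxy]-18-oxodotriacontanoate | COC(=O)CCCCCCCCCCCCCCCCC(=O)CCCCCCCCCCCCCCO[Si](C)(C)C(C)(C)C | intermediate
15 | methyl 32-hydroxy-18-oxodotriacontanoate | COC(=O)CCCCCCCCCCCCCCCCC(=O)CCCCCCCCCCCCCCO | intermediate
16 | potassium 18-hydrazinylidene-32-hydroxydotriacontanoate (not isolated) | [K+].[O-]C(=O)CCCCCCCCCCCCCCCCC(=NN)CCCCCCCCCCCCCCO | intermediate
17 | 32-hydroxydotriacontanoic acid | OC(=O)CCCCCCCCCCCCCCCCCCCCCCCCCCCCCCCO | intermediate
18 | 32-hydroxydotriacontanoic 2,4,6-trichlorobenzoic anhydride (not isolated) | O=C(OC(=O)CCCCCCCCCCCCCCCCCCCCCCCCCCCCCCCO)c1c(Cl)cc(Cl)cc1Cl | intermediate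
19 | oxacyclotritriacontan-2-one (32-dotriacontanolide, achiral) | O=C1CCCCCCCCCCCCCCCCCCCCCCCCCCCCCCCO1 | target

**Totals**

Total step count: 11.
Longest linear sequence: 9 steps (steps 1, 2, 3, 6, 7, 8, 9, 10, 11); fragment B takes 2 steps (4, 5).

**Three steps most likely to fail, each with a fallback**

Step 6 (boron aldol) is at risk from incomplete regiocontrol of enolisation and from the poor cold solubility of both waxy partners. The fallback sets out from ketone 5. Condensation with Me2NNH2 (EtOH, cat. AcOH, reflux) gives 2-{16-[(tert-butyldimethylsilyl)oxy]hexadecan-2-ylidene}-1,1-dimethylhydrazine F1. LiN(iPr)2 in THF at 0 °C metalates F1 only at the CH3 group, and this aza-enolate adds to aldehyde 8 at −78 °C (AcOH quench) to give the β-hydroxy hydrazone methyl rac-32-[(tert-butyldimethylsilyl)oxy]-18-(2,2-dimethylhydrazinylidene)-16-hydroxydotriacontanoate F2. Aqueous Cu(OAc)2 in THF at rt then hydrolyses the hydrazone. The fallback comes back to the route at β-hydroxy ketone 11, and any enone 13 formed by loss of water is used as well.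

Step 10 (Wolff–Kishner) is at risk from the harsh alkaline conditions at 200 °C, from foaming of the potassium soap and from incomplete reduction. The fallback sets out from keto ester 15. Ethane-1,2-dithiol with BF3·OEt2 in CH2Cl2 gives the dithiolane methyl 17-[2-(14-hydroxytetradecyl)-1,3-dithiolan-2-yl]heptadecanoate F3. Raney Ni in refluxing EtOH desulfurises F3 to methyl 32-hydroxydotriacontanoate F4. LiOH in THF/MeOH/H2O at 50 °C, then aq HCl, saponifies F4. The fallback comes back to the route at hydroxy acid 17.

Step 11 (macrolactonization) is at risk from oligomerisation and from the low solubility of the C32 hydroxy acid. The fallback sets out from hydroxy acid 17. Aqueous 48% HBr in AcOH with cat. H2SO4 at reflux gives 32-bromodotriacontanoic acid F5. Slow addition of F5 to Cs2CO3 in DMF at 80 °C under high dilution closes the ring by intramolecular O-alkylation of the cesium carboxylate instead of acyl activation. The fallback comes back to the route at target 19.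

**Further compounds**

F1 | step 6 | 2-{16-[(tert-butyldimethylsilyl)oxy]hexadecan-2-ylidene}-1,1-dimethylhydrazine (C=N isomer mixture) | CC(=NN(C)C)CCCCCCCCCCCCCCO[Si](C)(C)C(C)(C)C
F2 | step 6 | methyl rac-32-[(tert-butyldimethylsilyl)oxy]-18-(2,2-dimethylhydrazinylidene)-16-hydroxydotriacontanoate (racemic at C16, C=N isomer mixture) | COC(=O)CCCCCCCCCCCCCCC(O)CC(=NN(C)C)CCCCCCCCCCCCCCO[Si](C)(C)C(C)(C)C
F3 | step 10 | methyl 17-[2-(14-hydroxytetradecyl)-1,3-dithiolan-2-yl]heptadecanoate | COC(=O)CCCCCCCCCCCCCCCCC1(CCCCCCCCCCCCCCO)SCCS1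
F4 | step 10 | methyl 32-hydroxydotriacontanoate | COC(=O)CCCCCCCCCCCCCCCCCCCCCCCCCCCCCCCO
F5 | step 11 | 32-bromodotriacontanoic acid | OC(=O)CCCCCCCCCCCCCCCCCCCCCCCCCCCCCCCBr
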